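**Two clocks.** I started by setting the first step against the second, counting for each how many turnovers it gets in the run, in set-ups that share one charge and differ in vessel and dosing.

| flask | substrate | partner | time | remark |
|---|---|---|---|---|
| alpha | 26 mM | 26.0 mM (fed, over 1.60 h) | 2.0 h | a stirred flask in which partner is dosed at a steady rate over 1.60 h without added volume, worked up at 2.0 h |
| gamma | 26 mM | 26.0 mM |  | a single well-mixed tank run continuously and read at steady state, 2.0 h in it on average |
| theta | 26 mM (fed, over 1.60 h) | 26.0 mM | 2.0 h | a stirred flask in which substrate is dosed at a steady rate over 1.60 h without added volume, worked up at 2.0 h |
| eta | 26 mM | 26.0 mM | 2.0 h | everything together in a closed stirred flask, run for 2.0 h |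

    substrate + partner → intermediate (k1 = 0.051 L mol⁻¹ s⁻¹)
    intermediate → target (k2 = 7.6 × 10⁻⁵ s⁻¹)
    target ⇌ isomer of the product (K3 = 0.14, k3 = 2.3 × 10⁻⁴ s⁻¹)

* the set-up with the highest amount of target at the outlet or at the end, in percent of the substrate put in ("none" if the first two lie within 2 percentage points) (alpha / gamma / theta / eta / none)
* amount of target at the outlet or at the end, in percent of the substrate put in, alpha
* amount of target at the outlet or at the end, in percent of the substrate put in, gamma
* amount of target at the outlet or at the end, in percent of the substrate put in, theta
* amount of target at the outlet or at the end, in percent of the substrate put in, eta

- the stated concentrations are those of everything mixed, before any reaction; amounts are the same in each set-up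
- the feed brings no volume worth counting
- run time (alpha): 2.0 h

**Bench rule.** A turnover here is a step's rate per unit time multiplied by the run time. The first step at full charge gets F = 9.55 and the second gets S = 0.547, so the first is faster by a ratio of 17.4. The rule of thumb therefore calls the first step instantaneous and the second the rate-limiting step. Target and isomer of the product relax with a half-life of 0.103 h, shorter than the run, so I gave target 87.7% of their pool. For eta that made 37.0%.

**The border.** With equal charges all in at the start, as in eta, the substrate left falls as one over one plus the first step's turnovers so far. Summed over the run, the substrate still waiting costs a lag L = ln(1 + F) divided by 0.051 L mol⁻¹ s⁻¹ × 26 mM, which is 0.494 h. This is a quarter of the run, so the rule stops working here. I carried instead the working turnovers W, the second step's rate constant times the run time less the lag: W = 0.412.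

**My reckoning.** Eta came to 29.6%. For alpha and theta I also took off the middle of the dose, 0.800 h, and kept L, which is crude. That gave W = 0.193 and 15.4%, and by the symmetry of the first step's rate 15.4%. In gamma a tank balance left 27.5% of the substrate unreacted and passed on the share S over one plus S, giving 22.5%. My winner was eta.

**The forecast.** It named eta, since “the all-in batch forms it soonest and wins”, with 15.2% for alpha, 22.7% for gamma, 15.2% for theta and 26.6% for eta. My eta figure stands above the forecast's.

**The flask.** The simulation put eta first, with 29.0%, then gamma 22.7%, and alpha and theta 17.5% each. In eta at 2.00 h the intermediate still held 57.8% of the substrate charged, against 29.0% as target, and its half-life by the second step, 2.5 h, is longer than the run, which is what a W of 0.412 looks like in the flask. Left to 20.0 h, eta has W = 5.21, and its target stands at 86.1%.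

(The rate constants stand for no real mixture; the flask was simulated.)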